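The books are kept on the reagent.

in all of them: starting material 0.91 M
- summer: reagent 0.50 equiv; base 0.038 equiv; scavenger 0.30 equiv; run made earlier
- winter: reagent 0.50 equiv; base 0.21 equiv; scavenger 0.30 equiv; run made earlier
- beta: reagent 0.500 equiv; base 0.0500 equiv; scavenger 0.300 equiv; time 8.0 h
- epsilon: reagent 0.500 equiv; base 0.100 equiv; scavenger 0.300 equiv; time 8.0 h
- alpha: reagent 0.500 equiv; base 0.200 equiv; scavenger 0.300 equiv; time 8.0 h

| run | time / h | starting material / % | product / % |
|---|---|---|---|
| summer | 0.667 | 99.8 | 1.3 |
| summer | 2.00 | 97.2 | 2.2 |
| summer | 4.00 | 94.8 | 5.7 |
| summer | 6.00 | 91.7 | 8.1 |
| summer | 8.00 | 90.0 | 8.5 |
| winter | 0.667 | 98.9 | 0.9 |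
| winter | 2.00 | 96.9 | 2.1 |
| winter | 4.00 | 95.7 | 5.5 |
| winter | 6.00 | 93.2 | 7.4 |
| winter | 8.00 | 91.4 | 9.0 |

(readings scatter by 0.5 percentage points)

- what is said of released group includes idle adduct
- the numbers in the tables scatter with a standard deviation of 0.5 percentage points
- steps under discussion: released group -> by-product carried off; scavenger + released group -> scavenged by-product; base + released group <-> salt; starting material + reagent -> product + released group; reagent + released group <-> idle adduct; starting material + reagent + released group -> product + 2 released group

- part of the starting material that has reacted at the end, beta
- part of the starting material that has reacted at the end, epsilon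
- part of the starting material that has reacted at the end, alpha
- what raising the equivalents of base from its lowest to its highest value here does to the part of the starting material that has reacted (changes below 5 percentage points count as none) (it rises / it falls / no change)

At 0.500 equiv the reagent stands at 0.455 M against 0.91 M of starting material, which makes it the limiting reagent, and each mole of product takes one mole of it. At 8.00 h the summer and winter runs read, as loss of starting material and as product, a mean of 9.03% of the charge. These runs hold 0.038 equiv and 0.21 equiv of base, and their product readings there differ by 0.5 percentage points under a scatter of 0.5 points. So base stays out of this reckoning, and beta, epsilon and alpha, whose base lies between those charges, are booked alike: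

charged reagent: 0.455 M
into product: 0.0821 M
left, free or as idle adduct: 0.373 M

The entry for product needs a pace, 0.0103 M/h on average. The pace constant k is that rate for each molar of starting material times each molar of reagent, a second-order constant read from the readings.

first round, charged concentrations: k = 0.0248 /M/h

Both concentrations fall, so the midway ones go back in, c(starting material) = 0.869 M and c(reagent) = 0.414 M:

second round: k = 0.0285 /M/h

My reckoning therefore books 9.03% reacted in each of the new flasks, with no trend.

The forecast, a shade higher, gives 9.4%, 9.3% and 9.2%, with no change: “Base therefore has no visible effect across a range that brackets all three new charges.”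

The flasks give 9.37%, 9.08% and 9.06%: no change.

    released group → by-product carried off (k = 1.90 × 10⁻⁴ /s)
    scavenger + released group → scavenged by-product (k = 0.0140 /M/s)
    base + released group ⇌ salt, settled at all times (K = 51000 /M)
    starting material + reagent → product + released group (k = 8.00 × 10⁻⁶ /M/s)
    reagent + released group ⇌ idle adduct, settled at all times (K = 13.0 /M)
    starting material + reagent + released group → product + 2 released group (k = 0.00110 /M²/s)

Free base ends at 2.50% of its charge in beta and 55.2% in alpha, while the reacted part falls by 0.32 points. Taken to 4.00 h in epsilon, k gives 5.19% on the first round and 4.80% with the midway values, against 4.86% of product. A neighbour flask, with the equivalents and time of epsilon but 0.23 M of starting material, gets by k 2.63% on the first round, then 2.52% with the midway values, and that neighbour flask stands at 2.55%.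

The earlier runs and the new flask stem from a simulated flask for an exercise; noise was put on by code.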